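**Retrosynthetic overview**
1. The TBS ether on the C8' carbinol is removed last. Before that, the bond from the quaternary C3 to the side-chain CH2 is cut as a biomimetic conjugate addition of ferulenol (3-farnesyl-4-hydroxycoumarin) to O-TBS-falcarinolone (a vinyl diynyl ketone). This is the new step and it sets C3.
2. The vinyl ketone comes from a lithium diynide plus acrolein, followed by oxidation. The C8' carbinol comes from catalytic asymmetric addition of TMS-butadiyne to (Z)-dec-2-enal, and the Z-alkene from Lindlar reduction of dec-2-yn-1-ol.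
3. Ferulenol comes from Dieckmann-type closure of methyl O-(farnesylacetyl)salicylate. Farnesylacetic acid comes from (E,E)-farnesyl bromide and the enolate of ethyl acetate.
4. Ring order: the benzene ring is bought with methyl salicylate. The only ring formed is the pyranone (lactone) ring, closed before the quaternary centre is made.

Assumption: the SMILES decodes to 3S (quaternary carbon), 8'S, 9'Z and 2''E,6''E; the sense of induction given for (S,S)-ProPhenol and (R)-TRIP is by model, both antipodes are on sale, and the antipode is used if Mosher or ECD analysis shows the opposite sense.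

**Step 1**
Reactants: 1 dec-2-yn-1-ol
Product: 2 (Z)-dec-2-en-1-ol
Conditions: H2 (1 atm), Lindlar catalyst (Pd/CaCO3–Pb), quinoline, hexane/EtOAc, rt
Reagents that add atoms: none
Why: Lindlar semihydrogenation delivers H2 syn on poisoned Pd and gives the Z-alkene, while quinoline stops over-reduction.

**Step 2**
Reactants: 2 (Z)-dec-2-en-1-ol
Product: 3 (Z)-dec-2-enal
Conditions: IBX (1.3 equiv), DMSO, rt, 2 h, dark; used crude
Reagents that add atoms: none
Why: IBX oxidation is neutral (no acid or amine), so the allylic alcohol becomes the enal without Z-to-E isomerisation.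

**Step 3**
Reactants: 4 1,4-bis(trimethylsilyl)buta-1,3-diyne
Product: 6 buta-1,3-diyn-1-yl(trimethyl)silane, via lithium TMS-butadiynide 5 (not isolated)
Conditions: MeLi·LiBr (1.0 equiv), Et2O, 0 °C → rt; then sat. aq. NH4Cl
Reagents that add atoms: none
Why: In this mono-desilylation MeLi attacks one silicon and expels the acetylide, and the anionic monoacetylide resists a second attack, so protonation gives the terminal diyne.

**Step 4**
Reactants: 3 (Z)-dec-2-enal; 6 buta-1,3-diyn-1-yl(trimethyl)silane
Product: 8 (5S,6Z)-1-(trimethylsilyl)tetradeca-6-ene-1,3-diyn-5-ol, via methylzinc TMS-butadiynide 7 (not isolated)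
Conditions: (S,S)-ProPhenol (20 mol %), Ph3P=O (40 mol %), Me2Zn, toluene, 4 °C, 48 h; then sat. aq. NH4Cl
Reagents that add atoms: none
Why: In this ProPhenol dinuclear-zinc asymmetric alkynylation of an enal, one zinc binds the aldehyde and the other carries the diynyl group, which is delivered to the Re face of C=O to set 5S (the future C8').

**Step 5**
Reactants: 8 (5S,6Z)-1-(trimethylsilyl)tetradeca-6-ene-1,3-diyn-5-ol
Product: 9 tert-butyl(dimethyl){[(5S,6Z)-1-(trimethylsilyl)tetradeca-6-ene-1,3-diyn-5-yl]oxy}silane
Conditions: TBSCl, imidazole, DMF, 0 °C → rt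
Reagents that add atoms: tert-butyldimethylsilyl chloride, CC(C)(C)[Si](C)(C)Cl
Why: Standard imidazole-promoted O-silylation touches neither the C–O bond of the stereocentre nor the alkynyl C–Si bond.

**Step 6**
Reactants: 9 tert-butyl(dimethyl){[(5S,6Z)-1-(trimethylsilyl)tetradeca-6-ene-1,3-diyn-5-yl]oxy}silane
Product: 10 tert-butyl(dimethyl){[(5S,6Z)-tetradeca-6-ene-1,3-diyn-5-yl]oxy}silane
Conditions: K2CO3 (cat.), MeOH/THF, 0 °C, 30 min
Reagents that add atoms: none
Why: Base-catalysed methanolysis (protodesilylation) cleaves the C(sp)–SiMe3 bond far faster than the hindered O–TBS bond.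

**Step 7**
Reactants: 10 tert-butyl(dimethyl){[(5S,6Z)-tetradeca-6-ene-1,3-diyn-5-yl]oxy}silane; 11 acrolein
Product: 13 (8S,9Z)-8-(tert-butyldimethylsilyloxy)heptadeca-1,9-diene-4,6-diyn-3-ol (about 1:1 at C3), via lithium diynide 12 (not isolated)
Conditions: n-BuLi (1.0 equiv), THF, −78 °C; then 11, −78 °C; then sat. aq. NH4Cl
Reagents that add atoms: none
Why: The hard lithium acetylide adds 1,2 to acrolein, and the new C3 carbinol needs no control because it is oxidised in the next step.

**Step 8**
Reactants: 13 (8S,9Z)-8-(tert-butyldimethylsilyloxy)heptadeca-1,9-diene-4,6-diyn-3-ol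
Product: 14 (8S,9Z)-8-(tert-butyldimethylsilyloxy)heptadeca-1,9-diene-4,6-diyn-3-one (O-TBS-falcarinolone)
Conditions: activated MnO2, CH2Cl2, 0 °C → rt; filter through Celite; used at once
Reagents that add atoms: none
Why: MnO2 oxidises the doubly activated (allylic and propargylic) alcohol under neutral heterogeneous conditions, so the polymerisable vinyl ketone is isolated by filtration only and the silylated C8 is untouched.

**Step 9**
Reactants: 15 (2E,6E)-farnesyl bromide; 16 ethyl acetate
Product: 18 ethyl (4E,8E)-5,9,13-trimethyltetradeca-4,8,12-trienoate (ethyl farnesylacetate), via lithium enolate of ethyl acetate 17 (not isolated)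
Conditions: LDA (commercial solution), THF, −78 °C; then 15, DMPU, −78 → −20 °C
Reagents that add atoms: none
Why: SN2 alkylation of the ester enolate at the primary allylic carbon keeps the 2E,6E geometry of the chain.

**Step 10**
Reactants: 18 ethyl (4E,8E)-5,9,13-trimethyltetradeca-4,8,12-trienoate
Product: 19 (4E,8E)-5,9,13-trimethyltetradeca-4,8,12-trienoic acid (farnesylacetic acid)
Conditions: LiOH, THF/MeOH/H2O, rt; then cold 1 M HCl to pH 3
Reagents that add atoms: lithium hydroxide, [Li+].[OH-]
Why: Saponification by acyl–oxygen cleavage is followed by a short cold acidification that leaves the trisubstituted alkenes intact.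

**Step 11**
Reactants: 19 (4E,8E)-5,9,13-trimethyltetradeca-4,8,12-trienoic acid; 20 methyl salicylate
Product: 21 methyl 2-{[(4E,8E)-5,9,13-trimethyltetradeca-4,8,12-trienoyl]oxy}benzoate
Conditions: DCC, DMAP (cat.), CH2Cl2, 0 °C → rt
Reagents that add atoms: none
Why: Steglich esterification acylates the hydrogen-bonded phenol through the acylpyridinium ion without the acid that would cyclise the polyene.

**Step 12**
Reactants: 21 methyl 2-{[(4E,8E)-5,9,13-trimethyltetradeca-4,8,12-trienoyl]oxy}benzoate
Product: 23 ferulenol (4-hydroxy-3-[(2E,6E)-3,7,11-trimethyldodeca-2,6,10-trien-1-yl]-2H-chromen-2-one), via lithium ferulenolate 22 (not isolated)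
Conditions: LiHMDS (2.2 equiv), THF, −78 °C → rt; then cold 1 M HCl
Reagents that add atoms: none
Why: In this intramolecular Claisen (Dieckmann-type) condensation the aryl ester enolate attacks the ortho methyl ester in a 6-membered closure, and formation of the stabilised 4-oxidocoumarin drives the reaction and forms the pyranone ring.

**Step 13**
Reactants: 14 (8S,9Z)-8-(tert-butyldimethylsilyloxy)heptadeca-1,9-diene-4,6-diyn-3-one; 23 ferulenol
Product: 24 (3S)-3-[(8S,9Z)-8-(tert-butyldimethylsilyloxy)-3-oxoheptadeca-9-ene-4,6-diyn-1-yl]-3-[(2E,6E)-3,7,11-trimethyldodeca-2,6,10-trien-1-yl]chromane-2,4-dione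
Conditions: (R)-TRIP (10 mol %), 5 Å MS, toluene (0.05 M), −40 °C, dark, 48–72 h; 14 (1.2 equiv)
Reagents that add atoms: none
Why: Proposed new method: chiral-phosphoric-acid-catalysed enantioselective quaternising conjugate addition of a 3-alkyl-4-hydroxycoumarin to a vinyl diynyl ketone – the fully enolised 23 donates its C4–OH hydrogen bond to the phosphoryl oxygen (raising the nucleophilicity of C3) while the P–OH proton activates the s-cis ketone of 14, so both partners sit in one cyclic hydrogen-bonded array inside the 3,3'-(2,4,6-triisopropylphenyl) pocket; because the catalyst can anchor only at O4 and not on the lactone side, the flat benzopyranone has one allowed orientation, the farnesyl chain points out of the pocket, and the unsubstituted CH2= terminus (the least hindered of the three electrophilic sites of 14) reaches the Re face of C3 to give 3S; the base-free medium suppresses retro-Michael racemisation, amine-triggered ynone polymerisation and lactone opening, and the remote C8' centre has no influence; the closest known reaction types are phosphoric-acid-catalysed Michael additions of α-substituted β-keto esters to vinyl ketones (first stage of asymmetric Robinson annulations) and organocatalytic additions of unsubstituted 4-hydroxycoumarin to enones (warfarin type), neither of which builds a C3 quaternary centre on the non-chelating, W-shaped and much more acidic coumarin dicarbonyl.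

**Step 14**
Reactants: 24 (3S)-3-[(8S,9Z)-8-(tert-butyldimethylsilyloxy)-3-oxoheptadeca-9-ene-4,6-diyn-1-yl]-3-[(2E,6E)-3,7,11-trimethyldodeca-2,6,10-trien-1-yl]chromane-2,4-dione
Product: 25 (3S)-3-[(8S,9Z)-8-hydroxy-3-oxoheptadeca-9-ene-4,6-diyn-1-yl]-3-[(2E,6E)-3,7,11-trimethyldodeca-2,6,10-trien-1-yl]chromane-2,4-dione (CNP0346147.1)
Conditions: HF·pyridine, pyridine, THF, 0 °C → rt; pH 7 phosphate buffer work-up
Reagents that add atoms: none
Why: Buffered HF·pyridine cleaves the Si–O bond under mildly acidic, non-nucleophilic conditions, which avoids the base that would cause retro-Michael loss of C3 or lactone opening, so both stereocentres are kept.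

**Compound list**
1 | dec-2-yn-1-ol | CCCCCCCC#CCO | starting material
2 | (Z)-dec-2-en-1-ol | CCCCCCC/C=C\CO | intermediate
3 | (Z)-dec-2-enal | CCCCCCC/C=C\C=O | intermediate
4 | 1,4-bis(trimethylsilyl)buta-1,3-diyne | C[Si](C)(C)C#CC#C[Si](C)(C)C | starting material
5 | lithium 4-(trimethylsilyl)buta-1,3-diynide (formed in the flask) | [Li]C#CC#C[Si](C)(C)C | intermediate
6 | buta-1,3-diyn-1-yl(trimethyl)silane | C#CC#C[Si](C)(C)C | intermediate
7 | methylzinc 4-(trimethylsilyl)buta-1,3-diynide (formed in the flask) | C[Zn]C#CC#C[Si](C)(C)C | intermediate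
8 | (5S,6Z)-1-(trimethylsilyl)tetradeca-6-ene-1,3-diyn-5-ol | CCCCCCC/C=C\[C@H](O)C#CC#C[Si](C)(C)C | intermediate
9 | tert-butyl(dimethyl){[(5S,6Z)-1-(trimethylsilyl)tetradeca-6-ene-1,3-diyn-5-yl]oxy}silane | CCCCCCC/C=C\[C@H](O[Si](C)(C)C(C)(C)C)C#CC#C[Si](C)(C)C | intermediate
10 | tert-butyl(dimethyl){[(5S,6Z)-tetradeca-6-ene-1,3-diyn-5-yl]oxy}silane | CCCCCCC/C=C\[C@H](O[Si](C)(C)C(C)(C)C)C#CC#C | intermediate
11 | acrolein | C=CC=O | starting material
12 | lithium (5S,6Z)-5-(tert-butyldimethylsilyloxy)tetradeca-6-ene-1,3-diynide (formed in the flask) | CCCCCCC/C=C\[C@H](O[Si](C)(C)C(C)(C)C)C#CC#C[Li] | intermediate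
13 | (8S,9Z)-8-(tert-butyldimethylsilyloxy)heptadeca-1,9-diene-4,6-diyn-3-ol (C3 epimer mixture) | CCCCCCC/C=C\[C@H](O[Si](C)(C)C(C)(C)C)C#CC#CC(O)C=C | intermediate
14 | (8S,9Z)-8-(tert-butyldimethylsilyloxy)heptadeca-1,9-diene-4,6-diyn-3-one | CCCCCCC/C=C\[C@H](O[Si](C)(C)C(C)(C)C)C#CC#CC(=O)C=C | intermediate
15 | (2E,6E)-farnesyl bromide | BrC/C=C(\C)CC/C=C(\C)CCC=C(C)C | starting material
16 | ethyl acetate | CCOC(C)=O | starting material
17 | lithium enolate of ethyl acetate (formed in the flask) | [Li]OC(=C)OCC | intermediate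
18 | ethyl (4E,8E)-5,9,13-trimethyltetradeca-4,8,12-trienoate | CCOC(=O)CC/C=C(\C)CC/C=C(\C)CCC=C(C)C | intermediate
19 | (4E,8E)-5,9,13-trimethyltetradeca-4,8,12-trienoic acid | OC(=O)CC/C=C(\C)CC/C=C(\C)CCC=C(C)C | intermediate
20 | methyl salicylate | COC(=O)c1ccccc1O | starting material
21 | methyl 2-{[(4E,8E)-5,9,13-trimethyltetradeca-4,8,12-trienoyl]oxy}benzoate | COC(=O)c1ccccc1OC(=O)CC/C=C(\C)CC/C=C(\C)CCC=C(C)C | intermediate
22 | lithium ferulenolate (formed in the flask) | [Li]Oc1c(C/C=C(\C)CC/C=C(\C)CCC=C(C)C)c(=O)oc2ccccc12 | intermediate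
23 | ferulenol, 3-[(2E,6E)-farnesyl]-4-hydroxycoumarin | Oc1c(C/C=C(\C)CC/C=C(\C)CCC=C(C)C)c(=O)oc2ccccc12 | intermediate
24 | (3S)-3-[(8S,9Z)-8-(tert-butyldimethylsilyloxy)-3-oxoheptadeca-9-ene-4,6-diyn-1-yl]-3-[(2E,6E)-farnesyl]chromane-2,4-dione | CCCCCCC/C=C\[C@H](O[Si](C)(C)C(C)(C)C)C#CC#CC(=O)CC[C@@]1(C/C=C(\C)CC/C=C(\C)CCC=C(C)C)C(=O)Oc2ccccc2C1=O | intermediate
25 | (3S)-3-[(8S,9Z)-8-hydroxy-3-oxoheptadeca-9-ene-4,6-diyn-1-yl]-3-[(2E,6E)-farnesyl]chromane-2,4-dione (CNP0346147.1) | CCCCCCC/C=C\[C@H](O)C#CC#CC(=O)CC[C@@]1(C/C=C(\C)CC/C=C(\C)CCC=C(C)C)C(=O)Oc2ccccc2C1=O | target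

**Total step count:** 14.
**Longest linear sequence:** 9 steps (1, 2, 4, 5, 6, 7, 8, 13, 14, from dec-2-yn-1-ol).

**Three steps most likely to fail**

Step 13 (the proposed new step).
- Risks: a racemic background addition driven by the acidity of 23 itself, modest facial control, O-alkylation, or attack at the ynone carbons.
- Fallback (known chemistry): it sets out from 14 and 23 and comes back at 24. The union is run as an ordinary tertiary-amine-catalysed Michael addition (Et3N 5 mol %, CH2Cl2, 0 °C) with no control at C3. Because C8' is already a single enantiomer, the product is a roughly 1:1 pair of diastereomers, 24 and the (3R)-epimer of 24 F3. These are separated by preparative HPLC on an amylose-carbamate chiral phase, with C3 assigned by ECD comparison. Compound 24 then goes on to step 14.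

Step 4.
- Risks: Z-to-E isomerisation of 3 on the Lewis-acidic zinc, and only moderate ee with a Z-enal.
- Fallback: it sets out from 3, together with lithium acetylide 5 taken from step 3 before the quench, and comes back at 8. Compound 5 is added to 3 at −78 °C and quenched with aq. NH4Cl to give racemic (Z)-1-(trimethylsilyl)tetradeca-6-ene-1,3-diyn-5-ol F1. MnO2 in CH2Cl2 oxidises this to (Z)-1-(trimethylsilyl)tetradeca-6-ene-1,3-diyn-5-one F2. The ketone is then reduced with (S)-Alpine-Borane (Midland reduction, THF, rt), in which the rod-like diynyl group takes the small-group position of the boat-like transition state and gives 8. The stereocentre is thus set by reagent-controlled hydride transfer instead of C–C bond formation.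

Step 14.
- Risks: retro-Michael cleavage, opening of the activated aryl lactone, or ionisation of the doubly activated carbinol during desilylation of the finished skeleton.
- Fallback: it sets out from 14 and comes back at 25. The silyl group is removed before the union: HF·pyridine/pyridine in THF at 0 °C converts 14 into (8S,9Z)-8-hydroxyheptadeca-1,9-diene-4,6-diyn-3-one F4 (falcarinolone). This is used at once with 23 under the conditions of step 13 and gives 25 directly. No reagent then touches the chromane-2,4-dione after it is formed.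

**Further compounds**
F1 | step 4 | racemic (Z)-1-(trimethylsilyl)tetradeca-6-ene-1,3-diyn-5-ol | CCCCCCC/C=C\C(O)C#CC#C[Si](C)(C)C
F2 | step 4 | (Z)-1-(trimethylsilyl)tetradeca-6-ene-1,3-diyn-5-one | CCCCCCC/C=C\C(=O)C#CC#C[Si](C)(C)C
F3 | step 13 | (3R)-epimer of 24 | CCCCCCC/C=C\[C@H](O[Si](C)(C)C(C)(C)C)C#CC#CC(=O)CC[C@]1(C/C=C(\C)CC/C=C(\C)CCC=C(C)C)C(=O)Oc2ccccc2C1=O
F4 | step 14 | (8S,9Z)-8-hydroxyheptadeca-1,9-diene-4,6-diyn-3-one | CCCCCCC/C=C\[C@H](O)C#CC#CC(=O)C=C
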